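## Analysis of the target

Germacrane numbering is used for the target and for all intermediates.

- **Ring system.** Lychnopholide (28) has three rings.
  - Ring A is the ten-membered carbocycle C1–C10.
  - Ring B is the 3(2H)-furanone O–C3=C2–C1(=O)–C10. Its oxygen bridges C3 and C10 across ring A.
  - Ring C is the α-methylene-γ-butyrolactone O–C6–C7–C11(=C13H2)–C12(=O), trans-fused to ring A.
- **Rigidity.** Five atoms of ring A are sp2 (C1–C5), C10 is quaternary, and C4=C5 is Z. The ring is therefore rigid, strained and hard to close.
- **Stereocentres.** There are four.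
  - C6 (R), C7 (R) and C8 (S) are contiguous. O6, C11 and O8 lie on the same side of the zigzag chain C5–C9, and H6/H7 are trans.
  - The carbinol carbon C10 (R) is insulated from this triad by the C9 methylene group.
- **Sensitive groups.** These are the exocyclic methylene lactone (a Michael acceptor), the angelate (Z to E drift with nucleophiles), the cross-conjugated furanone–diene and the acyloxy groups at C6 and C8.
- **Feature that invites the chosen move.** C3, shared by rings A and B, bears no hydrogen and no carbon substituent and stands at the carbonyl oxidation level. It sits between the vinylic C4 and the C2–C1 pair.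
- **Consequence.** C2–C1 together with C10–O is only the hydrated, cyclised form of a tertiary propargylic alcohol. C3 can therefore be carbon monoxide (25).
- **Difficulty.** Ring A must be closed without loss of the Z-alkene. The remote C10 must be matched to the triad. All electrophilic groups must come late.

## Retrosynthetic reasoning

**28 to 26.** The C3–O bond of ring B is cut and the oxygen pattern is shifted back, which gives the isomeric γ-hydroxy alkynone 26 (C3 ketone, C1≡C2, free C10–OH). Ring B and the oxygen bridge then need no separate construction. The forward reaction has to add water across C1≡C2 (27) and close the five-membered ring on C3.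

**26 to 24 + 25.** Both C–C bonds of C3 (C3–C4 and C3–C2) are cut, and C3 leaves as 25. This is the only cut that opens ring A without touching a stereocentre or the Z-alkene. What remains is an open chain (24) that ends in a Z-vinyl iodide and a terminal alkyne. The forward step must insert 25 and join the two ends in one operation.

**24 to 21 + 22.** The C8–O ester bond is cut. The angelate is put on before ring closure, so that O8 cannot intercept the acyl-metal species and no acylation is needed on the strained product.

**21 to 9 + 19.** C7–C8 is cut with allylic transposition, so the C13=C11–C7–C8–OH array is read as a homoallylic alcohol. Flat butenolide 9 then holds only C6, and aldehyde 19 holds only C10. The forward allylation must set C7 anti to the C6 side chain. It must set C8 through a closed transition state and create the exocyclic methylene group.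

**9 to 8 to 6 + 7.** C7=C11 is cut (metathesis) and so is the O6–C12 ester bond. Ring C then comes from an alcohol and a commercial acid in two neutral steps. This matters because H6 of 9 is acidic.

**6 to 5, 4, 3 and 1.** C6–C7 is cut (vinyl addition to an enal) and C6 is resolved. The Z-iodoalkene comes from directed hydrometalation of alkynol 1, so the C4=C5 geometry is fixed in the first step.

**19 to 17, 15, 12 and 10 + 11 + 13.** The aldehyde carbon C8 is a cleaved allyl group, and C2 is a one-carbon homologation of the C1 carbonyl. C10 is the α-carbon of lactic acid (10), alkylated with 13 through its acetal 12 with retention.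

## Alternatives that were turned down

**Alternative 1:** the textbook cut of C6–C7 together with the lactone O–C12 bond.
- *Forward key step:* the Z-enal of seco bromide A1 is attacked by its own 2-(bromomethyl)enoate under zinc or divalent chromium. The C6 alkoxide then lactonises.
- *Reasons for turning it down:*
  - A1 must already hold ring B, C8 and C10, so the route is linear and carries the dienone for many steps.
  - Its Z-enal is vinylogously conjugated to the furanone carbonyl, so reversible addition at C5 isomerises it to the E form, which cannot close.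
  - C6 and C7 would both arise in a macrocyclic transition state from an acyclic allylmetal that can change its geometry.

**Alternative 2:** ring A made by three-atom ring expansion.
- *Forward key step:* diazoketone A2 holds O, C3, C4=C5, C6 and C7 in a dihydropyran. It would give a metal carbene at C10, then a cyclic oxonium ylide, and a [2,3] shift would give A3.
- *What it wins:* the Z-alkene, the oxygen bridge, C9–C10 and the C10 stereocentre in one step.
- *Reasons for turning it down:*
  - The shift leaves C7=C8 as an alkene.
  - Coplanarity of C10 with the enone holds C10 anti to C6 about the O–C7 bond, so this alkene should be E.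
  - Ring C then needs carbon at the central atom C7 of an allylic unit and oxygen at C8, added syn on one face. No short reliable method exists for that, and some six further steps would be needed.
  - The methyl-bearing carbene can also decay by 1,2-hydride shift.

**Alternative 3:** C4=C5 made by ring contraction.
- *Forward key step:* eleven-membered sulfone A4 would undergo a Ramberg–Bäcklund reaction with extrusion of the sulfonyl bridge.
- *Reasons for turning it down:*
  - A4 is as complex as the target, with all four stereocentres and rings B and C.
  - The sulfide stage is incompatible with the exocyclic methylene lactone.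
  - The strong base needed would attack the lactone, the angelate and H6.
  - The contraction adds steps without removing any problem.

Key step: step 13

Remark: acetal 12 is also an article of commerce; if it is bought, step 7 falls away.

## Route

Step 1
Reactants: 1 but-2-yn-1-ol
Product: 3 (Z)-3-iodobut-2-en-1-ol, via sodium alkenylalanate 2 (not isolated)
Conditions: NaAlH2(OCH2CH2OMe)2, THF, 0 °C to rt; I2, −78 °C; aq. work-up
Reagents that add atoms: iodine, II
Why: Hydroxyl-directed trans-hydroalumination puts aluminium on C4 inside the five-membered ring of 2. Iodinolysis with retention gives only the Z-iodide, which fixes the C4=C5 geometry of 28.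

Step 2
Reactants: 3 (Z)-3-iodobut-2-en-1-ol
Product: 4 (Z)-3-iodobut-2-enal
Conditions: MnO2, CH2Cl2, rt
Reagents that add atoms: none
Why: Allylic oxidation on MnO2 is neutral. The Z-enal should keep its geometry if it is used at once.

Step 3
Reactants: 4 (Z)-3-iodobut-2-enal
Product: 5 racemic (Z)-5-iodohexa-1,4-dien-3-ol
Conditions: CH2=CHMgBr, THF, −78 °C; H2O
Reagents that add atoms: vinylmagnesium bromide, C=C[Mg]Br
Why: Grignard 1,2-addition to an enal forms C6–C7. The C–I bond does not exchange with a vinyl Grignard reagent at this temperature.

Step 4
Reactants: 5 racemic (Z)-5-iodohexa-1,4-dien-3-ol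
Product: 6 (S,Z)-5-iodohexa-1,4-dien-3-ol
Conditions: Ti(OiPr)4, L-(+)-diisopropyl tartrate, tBuOOH (0.55 equiv), 4 Å MS, CH2Cl2, −20 °C
Reagents that add atoms: none
Why: This is a Sharpless kinetic resolution. With the L-(+)-tartrate the R-alcohol is epoxidised at its unsubstituted vinyl group, while the electron-poor Z-iodoalkene is inert. The S-alcohol is recovered, which sets C6.

Step 5
Reactants: 6 (S,Z)-5-iodohexa-1,4-dien-3-ol; 7 2-(bromomethyl)acrylic acid
Product: 8 (3S,4Z)-5-iodohexa-1,4-dien-3-yl 2-(bromomethyl)prop-2-enoate
Conditions: DCC, DMAP (5 mol %), CH2Cl2, −20 to 0 °C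
Reagents that add atoms: none
Why: Steglich esterification leaves the C6–O bond untouched. Low temperature and little DMAP spare the allylic bromide.

Step 6
Reactants: 8 (3S,4Z)-5-iodohexa-1,4-dien-3-yl 2-(bromomethyl)prop-2-enoate
Product: 9 (5S)-3-(bromomethyl)-5-[(1Z)-2-iodoprop-1-en-1-yl]furan-2(5H)-one
Conditions: RuCl2(H2IMes)(=CH-C6H4-2-OiPr) (second-generation Hoveyda–Grubbs catalyst, 5 mol %), toluene, 60 °C, argon sparge
Reagents that add atoms: none
Why: Ring-closing metathesis loads on the monosubstituted C7 vinyl group and closes the five-membered ring on the 1,1-disubstituted acrylate. The trisubstituted iodoalkene is inert, allylic bromides are tolerated by ruthenium alkylidenes, and the neutral medium protects the acidic H6.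

Step 7
Reactants: 10 (S)-lactic acid; 11 pivalaldehyde
Product: 12 (2S,5S)-2-tert-butyl-5-methyl-1,3-dioxolan-4-one
Conditions: p-TsOH (cat.), pentane, reflux, Dean–Stark trap; crystallisation
Reagents that add atoms: none
Why: Acid-catalysed acetalisation stores the chirality of 10 in a new acetal centre. The cis isomer is obtained pure by crystallisation.

Step 8
Reactants: 12 (2S,5S)-2-tert-butyl-5-methyl-1,3-dioxolan-4-one; 13 allyl bromide
Product: 15 (2S,5R)-2-tert-butyl-5-methyl-5-(prop-2-en-1-yl)-1,3-dioxolan-4-one, via lithium enolate 14 (not isolated)
Conditions: LiN(iPr)2, THF, −78 °C; then 13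
Reagents that add atoms: none
Why: This is self-regeneration of the stereocentre. Planar enolate 14 is alkylated anti to the tert-butyl group, so allyl takes the place of H with retention and sets C10 (R).

Step 9
Reactants: 15 (2S,5R)-2-tert-butyl-5-methyl-5-(prop-2-en-1-yl)-1,3-dioxolan-4-one
Product: 17 (R)-3-methylhex-5-en-1-yn-3-ol, via lactol 16 (not isolated)
Conditions: iBu2AlH, CH2Cl2, −78 °C; then MeOH, K2CO3, dimethyl (1-diazo-2-oxopropyl)phosphonate, −78 °C to rt
Reagents that add atoms: dimethyl (1-diazo-2-oxopropyl)phosphonate, COP(=O)(OC)C(=[N+]=[N-])C(C)=O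
Why: This is the one-pot reduction and Ohira–Bestmann homologation of an ester. Lactol 16 opens in basic methanol, loses its acetal aldehyde and gives the α-hydroxy aldehyde, which is converted into the alkyne (C2 added). The quaternary C10 cannot epimerise.

Step 10
Reactants: 17 (R)-3-methylhex-5-en-1-yn-3-ol
Product: 19 (R)-3-hydroxy-3-methylpent-4-ynal, via ozonide 18 (not isolated)
Conditions: O3, CH2Cl2, −78 °C (Sudan Red 7B end point); Me2S
Reagents that add atoms: ozone, [O-][O+]=O
Why: In this ozonolysis the terminal alkene reacts far faster than the terminal alkyne, and the dye marks the end point. Aldehyde 19 is used crude.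

Step 11
Reactants: 9 (5S)-3-(bromomethyl)-5-[(1Z)-2-iodoprop-1-en-1-yl]furan-2(5H)-one; 19 (R)-3-hydroxy-3-methylpent-4-ynal
Product: 21 (4R,5S)-4-[(1S,3R)-1,3-dihydroxy-3-methylpent-4-yn-1-yl]-5-[(1Z)-2-iodoprop-1-en-1-yl]-3-methylideneoxolan-2-one, via allylchromium dichloride 20 (not isolated)
Conditions: CrCl2 (nickel-free), THF, 0 °C to rt; aq. work-up
Reagents that add atoms: none
Why: In this Nozaki–Hiyama allylation, 20 attacks through its γ-carbon C7 on the face anti to the C6 side chain (H6/H7 trans), which forms C7–C8 and the exocyclic C11=C13. The ring locks the allylmetal in the E-crotyl sense, so the Zimmerman–Traxler chair with C9 equatorial gives the anti adduct, which is 8S. Without nickel the vinyl iodide is not touched.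

Step 12
Reactants: 21 open-chain diol; 22 angelic acid
Product: 24 C8 (Z)-2-methylbut-2-enoate of 21 (seco iodide), via mixed anhydride 23 (not isolated)
Conditions: 2,4,6-Cl3C6H2COCl, Et3N, toluene, rt; then 21, 75 °C
Reagents that add atoms: none
Why: Yamaguchi-type mixed-anhydride esterification without a nucleophilic catalyst avoids the addition–elimination path that turns angelate into tiglate. Only the secondary C8–OH reacts, and the tertiary propargylic C10–OH stays free.

Step 13
Reactants: 24 seco iodide; 25 carbon monoxide
Product: 26 ten-membered alkynone (6R,7R,8S,10R; ring A closed, C3 ketone, C1≡C2, free C10–OH)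
Conditions: PdCl2(PPh3)2 (10 mol %), CuI (10 mol %), Et3N, CO (3 bar), THF, 40 °C, syringe-pump addition of 24 (final 1 mM)
Reagents that add atoms: none
Why: Proposed new method: Zerovalent palladium adds oxidatively to the C4–I bond with retention of the Z geometry and 25 inserts to give the C3 acylpalladium iodide; CuI/Et3N turn the C2–H alkyne into its copper acetylide, which transmetalates within the same molecule, and reductive elimination forms C3–C2. The closest known reactions are the intermolecular carbonylative Sonogashira synthesis of alkynones from vinyl iodides, the carbonylative Stille closure of macrocyclic dienones and the palladium-mediated closure of ten-membered enediynes; new is the use of the acyl/acetylide pair to close a medium ring. One ring is closed, ring A, end to end through an eleven-membered acyl(alkynyl)palladacycle, with two C–C bonds made and one carbon added. No stereocentre is formed, and C6, C7, C8 and C10 are not epimerisable under Et3N. Carbonylation is chosen over direct coupling by the substrate itself, since coupling without 25 would need a nine-membered Z-enyne, whereas 26 should have only cyclodecyne-like strain, its C3···C10 gap of about 4 Å being bridged by the seven-bond chain that spans a still shorter gap in 28. Cyclisation is favoured over oligomerisation by slow addition, by the Z-alkene and the trans-lactone, which turn both chain ends to the same side, and by the gem-disubstituted C10. O8 is already acylated and the tertiary C10–OH is too hindered to capture the acylpalladium, and insertion into C11=C13 would need a bridged bicyclo[3.2.1] transition state that CO uptake under pressure should outrun.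

Step 14
Reactants: 26 ten-membered alkynone
Product: 28 lychnopholide, via cyclic 1,3-diketone 27 (not isolated)
Conditions: (4-CF3C6H4)3PAuCl (5 mol %), AgOTf (5 mol %), moist toluene, rt
Reagents that add atoms: none
Why: This is the monovalent-gold-catalysed isomerisation of γ-hydroxy alkynones to 3(2H)-furanones. Traces of water add at C1, the β-carbon of the activated and strained alkynone, to give 27. The C10–OH then closes ring B by 5-exo-trig attack on the C3 carbonyl and water is lost again. The neutral conditions spare the methylene lactone and the angelate.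

## Compound list

1 | but-2-yn-1-ol | CC#CCO | starting material
2 | sodium alkenylalanate (five-membered C4–Al–O chelate) | CC1=CCO[Al-]1(OCCOC)OCCOC.[Na+] | intermediate
3 | (Z)-3-iodobut-2-en-1-ol | C/C(I)=C/CO | intermediate
4 | (Z)-3-iodobut-2-enal | C/C(I)=C/C=O | intermediate
5 | racemic (Z)-5-iodohexa-1,4-dien-3-ol | C=CC(O)/C=C(/C)I | intermediate
6 | (S,Z)-5-iodohexa-1,4-dien-3-ol | O[C@@H](C=C)/C=C(/C)I | intermediate
7 | 2-(bromomethyl)acrylic acid | C=C(CBr)C(=O)O | starting material
8 | (3S,4Z)-5-iodohexa-1,4-dien-3-yl 2-(bromomethyl)prop-2-enoate | C=C(CBr)C(=O)O[C@@H](C=C)/C=C(/C)I | intermediate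
9 | (5S)-3-(bromomethyl)-5-[(1Z)-2-iodoprop-1-en-1-yl]furan-2(5H)-one | O=C1O[C@@H](C=C1CBr)/C=C(/C)I | intermediate
10 | (S)-lactic acid | C[C@H](O)C(=O)O | starting material
11 | pivalaldehyde | CC(C)(C)C=O | starting material
12 | (2S,5S)-2-tert-butyl-5-methyl-1,3-dioxolan-4-one | C[C@@H]1O[C@H](C(C)(C)C)OC1=O | intermediate
13 | allyl bromide | C=CCBr | starting material
14 | lithium enolate of 12 | CC1=C([O-])O[C@@H](C(C)(C)C)O1.[Li+] | intermediate
15 | (2S,5R)-2-tert-butyl-5-methyl-5-(prop-2-en-1-yl)-1,3-dioxolan-4-one | C[C@]1(CC=C)O[C@H](C(C)(C)C)OC1=O | intermediate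
16 | (2S,5R)-2-tert-butyl-5-methyl-5-(prop-2-en-1-yl)-1,3-dioxolan-4-ol (lactol, C4 epimers) | C[C@]1(CC=C)O[C@H](C(C)(C)C)OC1O | intermediate
17 | (R)-3-methylhex-5-en-1-yn-3-ol | C#C[C@](C)(O)CC=C | intermediate
18 | ozonide of 17 (1,2,4-trioxolane) | C#C[C@](C)(O)CC1OCOO1 | intermediate
19 | (R)-3-hydroxy-3-methylpent-4-ynal | C#C[C@](C)(O)CC=O | intermediate
20 | allylchromium dichloride from 9 | O=C1O[C@@H](C=C1C[Cr](Cl)Cl)/C=C(/C)I | intermediate
21 | (4R,5S)-4-[(1S,3R)-1,3-dihydroxy-3-methylpent-4-yn-1-yl]-5-[(1Z)-2-iodoprop-1-en-1-yl]-3-methylideneoxolan-2-one | C=C1C(=O)O[C@H](/C=C(/C)I)[C@H]1[C@@H](O)C[C@@](C)(O)C#C | intermediate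
22 | angelic acid, (Z)-2-methylbut-2-enoic acid | C/C=C(/C)C(=O)O | starting material
23 | angelic 2,4,6-trichlorobenzoic anhydride | C/C=C(/C)C(=O)OC(=O)c1c(Cl)cc(Cl)cc1Cl | intermediate
24 | C8 angelate of 21 (seco iodide) | C=C1C(=O)O[C@H](/C=C(/C)I)[C@H]1[C@@H](OC(=O)/C(C)=C\C)C[C@@](C)(O)C#C | intermediate
25 | carbon monoxide | [C-]#[O+] | starting material
26 | ten-membered alkynone (6R,7R,8S,10R) | C=C1C(=O)O[C@@H]2/C=C(/C)C(=O)C#C[C@](C)(O)C[C@H](OC(=O)/C(C)=C\C)[C@@H]12 | intermediate
27 | cyclic 1,3-diketone (hydrate of 26) | C=C1C(=O)O[C@@H]2/C=C(/C)C(=O)CC(=O)[C@](C)(O)C[C@H](OC(=O)/C(C)=C\C)[C@@H]12 | intermediate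
28 | lychnopholide | C=C1C(=O)O[C@@H]2/C=C(/C)C3=CC(=O)[C@@](C)(C[C@H](OC(=O)/C(C)=C\C)[C@@H]12)O3 | target

## Step count and least certain steps

Total: 14 steps. Longest linear sequence: 10 steps (steps 1–6 and 11–14). Steps 7–10 form the second branch.

**Step 13 (key step, proposed new method).**
- *What may go wrong:* the two chain ends may fail to meet, so that the acylpalladium is consumed by intermolecular coupling (oligomerisation). It may also be consumed by insertion into the exocyclic methylene group before transmetalation.
- *Fallback:* the order of events is reversed with known reactions, and ring A is closed at C7–C8 instead. The sequence sets out from 6, 17, 25, 7 and 22 and comes back at 28.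
  1. Alcohol 6 is silylated to the silyl ether F1.
  2. An intermolecular carbonylative Sonogashira reaction of F1 with 17 and 25 gives the open alkynone F2.
  3. Gold catalysis as in step 14 gives the 2-allylfuranone F3.
  4. HF·pyridine frees the alcohol F4.
  5. Esterification with 7 gives the acrylate F5.
  6. Ring-closing metathesis gives the butenolide bromide F6.
  7. Lemieux–Johnson cleavage (OsO4, NaIO4) of the only remaining monosubstituted alkene gives the aldehyde F7.
  8. Intramolecular Nozaki–Hiyama allylation (CrCl2, high dilution) closes ring A and gives the C8 alcohol F8 with the same stereocontrol as in step 11.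
  9. Acylation with 23 gives 28.

**Step 11.**
- *What may go wrong:* the simple diastereoselection at C8 may erode if the chelating β-hydroxy aldehyde reacts through a boat or open transition state. The C8 chromium alkoxide may also attack C12 and shift the lactone from O6 to O8.
- *Fallback:* C8 is set by inversion instead of by the transition state. The allylation of 19 with 9 is run in aqueous medium (zinc, NH4Cl), where the alkoxide is protonated at once. The 8-epimer F9 is not discarded but esterified with 22 under Mitsunobu conditions, which inverts C8. This sets out from 9 and 19 and comes back at 24.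

**Step 14.**
- *What may go wrong:* the gold catalyst may be held by the other π-systems, or hydration may take the wrong regiochemical course, so that the strained alkynone decays by unselective addition.
- *Fallback:* the classical amine route, which sets out from 26 and comes back at 28.
  1. Excess diethylamine adds to C1 of 26 and, reversibly, to C13, to give the bis-adduct F10.
  2. Aqueous acetic acid closes ring B and gives the amine-masked furanone F11.
  3. Methyl iodide gives the ammonium salt F12.
  4. NaHCO3 eliminates the amine and restores C11=C13.

**Step 10.**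
- *What may go wrong:* ozone may begin to attack the alkyne. The β-hydroxy aldehyde may also be lost by retro-aldol cleavage or self-condensation during isolation.
- *Fallback:* the aldehyde is never isolated. Compound 17 is dihydroxylated (OsO4, N-methylmorpholine N-oxide) to the triol F13. NaIO4 cleaves F13 in THF/H2O to 19 in the flask. Bromide 9 and indium powder are added to the same aqueous mixture for a Barbier allylation. This sets out from 17 and comes back at 21.

## Further compounds

F1 | step 13 | (3S,4Z)-3-(tert-butyldimethylsilyloxy)-5-iodohexa-1,4-diene | CC(C)(C)[Si](C)(C)O[C@@H](C=C)/C=C(/C)I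
F2 | step 13 | open alkynone from F1, 17 and 25 | CC(C)(C)[Si](C)(C)O[C@@H](C=C)/C=C(/C)C(=O)C#C[C@](C)(O)CC=C
F3 | step 13 | (2R)-2-allyl-2-methyl-3(2H)-furanone with silylated C6 side chain | CC(C)(C)[Si](C)(C)O[C@@H](C=C)/C=C(/C)C1=CC(=O)[C@@](C)(CC=C)O1
F4 | step 13 | C6 alcohol from F3 | O[C@@H](C=C)/C=C(/C)C1=CC(=O)[C@@](C)(CC=C)O1
F5 | step 13 | 2-(bromomethyl)acrylate of F4 | C=C(CBr)C(=O)O[C@@H](C=C)/C=C(/C)C1=CC(=O)[C@@](C)(CC=C)O1
F6 | step 13 | 3-(bromomethyl)butenolide with allylfuranone | O=C1O[C@@H](C=C1CBr)/C=C(/C)C2=CC(=O)[C@@](C)(CC=C)O2
F7 | step 13 | 3-(bromomethyl)butenolide with C8 aldehyde | O=C1O[C@@H](C=C1CBr)/C=C(/C)C2=CC(=O)[C@@](C)(CC=O)O2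
F8 | step 13 | 8-O-deangeloyl-lychnopholide | C=C1C(=O)O[C@@H]2/C=C(/C)C3=CC(=O)[C@@](C)(C[C@H](O)[C@@H]12)O3
F9 | step 11 | 8-epimer of 21 | C=C1C(=O)O[C@H](/C=C(/C)I)[C@H]1[C@H](O)C[C@@](C)(O)C#C
F10 | step 14 | bis-adduct of 26 and diethylamine (C1 enaminone, C13 amine, C11 epimers) | CCN(CC)CC1C(=O)O[C@@H]2/C=C(/C)C(=O)C=C(N(CC)CC)[C@](C)(O)C[C@H](OC(=O)/C(C)=C\C)[C@@H]12
F11 | step 14 | 13-diethylamino-11,13-dihydrolychnopholide (C11 epimers) | CCN(CC)CC1C(=O)O[C@@H]2/C=C(/C)C3=CC(=O)[C@@](C)(C[C@H](OC(=O)/C(C)=C\C)[C@@H]12)O3
F12 | step 14 | methiodide of F11 | CC[N+](C)(CC)CC1C(=O)O[C@@H]2/C=C(/C)C3=CC(=O)[C@@](C)(C[C@H](OC(=O)/C(C)=C\C)[C@@H]12)O3.[I-]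
F13 | step 10 | (4R)-4-methylhex-5-yne-1,2,4-triol (C2 epimers) | C#C[C@](C)(O)CC(O)CO
A1 | alternative 1 | seco Z-enal with (Z)-2-(bromomethyl)enoate (8S,10R) | O=C/C=C(/C)C1=CC(=O)[C@@](C)(C[C@H](OC(=O)/C(C)=C\C)/C=C(\CBr)C(=O)OC)O1
A2 | alternative 2 | dihydropyran diazoketone (6R,7S; Z exocyclic enol ether) | C=C[C@@H]1O/C(=C\C(=O)C(C)=[N+]=[N-])C(C)=C[C@H]1O[Si](C)(C)C(C)(C)C
A3 | alternative 2 | ring-expanded bridged furanone with E C7=C8 | CC(C)(C)[Si](C)(C)O[C@@H]2/C=C(/C)C3=CC(=O)[C@@](C)(C/C=C/2)O3
A4 | alternative 3 | eleven-membered sulfone (sulfonyl bridge between C4 and C5) | C=C1C(=O)O[C@@H]2CS(=O)(=O)C(C)C3=CC(=O)[C@@](C)(C[C@H](OC(=O)/C(C)=C\C)[C@@H]12)O3
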